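**Counting turnovers.** I had 5 questions and 2 earlier runs, and I answered them by counting how often each catalyst has to work.

| setting | Friday's | Monday's | alpha | gamma | beta | delta |
|---|---|---|---|---|---|---|
| substrate | 0.010 M | 0.010 M | 0.010 M | 0.010 M | 0.010 M | 0.010 M |
| reagent | 1 equiv | 2.2 equiv | 1.50 equiv | 1.50 equiv | 1.50 equiv | 1.50 equiv |
| free catalyst | 6.2 mol% | 6.2 mol% | 6.2 mol% | 6.2 mol% | 6.2 mol% | 6.2 mol% |
| temperature | 35 °C | 57 °C | 25 °C | 65 °C |  | 45 °C |
| remark | run made earlier | run made earlier |  |  | at 25 °C until 40 min, from then on at 65 °C |  |
| time |  |  | 50 min | 50 min | 50 min | 50 min |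

- Friday's (time / min: target / %, substrate / %): 3.00: 2.6, 92.3; 10.0: 9.6, 83.1; 20.0: 17.8, 76.0; 25.0: 23.6, 70.8; 40.0: 32.0, 61.9
- Monday's (time / min: target / %, substrate / %): 2.50: 13.1, 80.9; 5.00: 28.2, 65.3; 8.00: 39.0, 55.2; 10.0: 45.5, 48.7; 12.0: 50.8, 45.4

(readings scatter by 1 percentage point)

- the flask with the highest amount of target, in percent of the substrate charged ("all alike" if they lie within 1.5 percentage points) (alpha / gamma / beta / delta / all alike)
- final target, as a percentage of the substrate charged, in alpha
- final target, as a percentage of the substrate charged, in gamma
- final target, as a percentage of the substrate charged, in beta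
- final target, as a percentage of the substrate charged, in delta

- the numbers in the tables scatter by 1 percentage point (one standard deviation)

**First instants.** Substrate was lost ahead of target. Monday's first reading, at 2.50 min, lacks 6 percentage points of the charge, close to the 6.2 mol% of catalyst, and Friday's last reading lacks 6.1 points. So I read the catalyst as taking up substrate quickly and holding it.

**The middle.** After that, each catalyst must repeat its work. With target counted per catalyst charged, a full conversion asks 16.1 turnovers of each catalyst, the turnover bill, which is one over the loading. Paying it in 50 min takes a pace of 0.322 min⁻¹. Friday's run averaged 0.129 min⁻¹ and Monday's 0.683 min⁻¹.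

**The end.** In Monday's run the later turnovers came slower: the pace read 0.910 min⁻¹ up to 5.00 min but 0.521 min⁻¹ afterwards.

**My reckoning.** At Friday's pace, 50 min pays 6.45 turnovers, or 40.1 % target. Alpha runs colder than Friday's, though with more reagent, so I put it below that figure. Monday's pace, read up to 12.0 min, was twice what the bill needs, so I expected gamma, at 65 °C throughout, to come first, short of full conversion. Delta lay between, and I named no figure for it or for beta.

**The forecast.** It chose gamma, with 26 % in alpha, 88 % in gamma, 62 % in beta and 64 % in delta. It averaged two predictions, one with the reagent first order and one with it zero order, since “Temperature and reagent changed together”.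

**The result.** Gamma led with 87.9 %, and alpha gave 30.4 %, beta 55.7 % and delta 73.2 %. The forecast stood 9.2 points low on delta and 6.3 points high on beta.

    substrate + free catalyst → catalyst intermediate A (k = 93.3 M⁻¹ min⁻¹, Ea = 55.0 kJ mol⁻¹)
    reagent + catalyst intermediate A ⇌ catalyst intermediate B (K = 87.0 M⁻¹, k = 11.8 M⁻¹ min⁻¹, Ea = 50.0 kJ mol⁻¹, ΔH = −16.0 kJ mol⁻¹)
    catalyst intermediate B → released group + catalyst intermediate C (k = 1.07 min⁻¹, Ea = 85.0 kJ mol⁻¹)
    catalyst intermediate C ⇌ free catalyst + target (K = 0.0100 M, k = 7.51 min⁻¹, Ea = 77.0 kJ mol⁻¹, ΔH = −58.0 kJ mol⁻¹)
    (constants at 25 °C)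

**Alpha's bill.** Alpha paid 4.89 of its 16.1 turnovers. Its target stood at 30.4 % because of the time of reading: left until 500 min, alpha stands at 96.9 %, which is 67 points more. At 50 min, 64 % of its substrate and 79 % of its reagent remained, and catalyst intermediate A, the resting state, held 71.4 % of the catalyst.

**A dilute neighbour.** Take alpha at 0.0025 M substrate, with the same equivalents, loading and time. The bill stays 16.1, but substrate and reagent each stand at a quarter of alpha's, so I expected that share of alpha's turnovers: 1.23, or 7.61 % target. The computed flask gives 8.76 %, which is 1.41 turnovers.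

(All runs are calculated for an exercise; scatter was added.)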